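## Retrosynthetic overview

1. The pyran ring of the chromene is closed last, by gold-catalysed 6-endo hydroarylation of an aryl tertiary-propargyl ether. The aryl–O bond is made by adding the tertiary alkoxide to the quinone monoketal of 2,4-dimethoxyphenol and rearomatising, so the carbinol C–O bond is never broken.
2. The tertiary carbinol comes from asymmetric alkynylation of a methyl ketone, whose 3-oxobutyl chain is unmasked from a (3,5-dimethylisoxazol-4-yl)methyl group.
3. The exocyclic methylene comes from a 2,2,6-trisubstituted cyclohexanone. The secondary methyl centre is set by reagent-controlled protonation of its silyl enol ether.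
4. The carbocycle and its quaternary centre are not built: 2,6-dimethylphenol is C-alkylated at an ortho carbon with loss of aromaticity (key step, enantioselective), and the dienone is then hydrogenated.
5. Ring order: carbocycle first (from the phenol), benzene ring of the chromene carried in as a dearomatised/rearomatised phenol, pyran ring last.

Assumption: metal salts formed from a reactant by simple deprotonation in the flask (phenolate, alkoxide) are not numbered; every other species that forms and reacts on is.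

## Route

Step 1
Reactants: 1 2,6-dimethylphenol; 2 4-(bromomethyl)-3,5-dimethyl-1,2-oxazole
Product: 3 (6S)-6-[(3,5-dimethyl-1,2-oxazol-4-yl)methyl]-2,6-dimethylcyclohexa-2,4-dien-1-one
Conditions: n-BuLi, LiBr, chiral tetraamine L* (1.1 equiv), toluene, −78 → −45 °C; cold work-up, crude dienone used at once [L* = (R)-N1-[2-(dimethylamino)ethyl]-N1,N2-dimethyl-N2-[1-phenyl-2-(piperidin-1-yl)ethyl]ethane-1,2-diamine]
Reagents that add atoms: none
Why: Proposed new method: lithium 2,6-dimethylphenolate in a non-polar solvent is alkylated by reactive benzylic-type halides at the ortho carbon through a cyclic O–Li···Br contact (O-alkylation is suppressed by aggregation), and a chiral tetradentate amine bound to lithium should make the two faces of the phenolate unequal so that the quaternary centre forms as the (S)-dienone (which antipode of L* does this is fixed in the first run); the closest known reaction types are the racemic ortho-C-alkylative dearomatisation of sodium 2,6-dimethylphenolate with allyl and benzyl halides in toluene and the enantioselective benzylation of lithium enolates complexed by chiral polyamine ligands.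

Step 2
Reactants: 3 (6S)-6-[(3,5-dimethyl-1,2-oxazol-4-yl)methyl]-2,6-dimethylcyclohexa-2,4-dien-1-one
Product: 4 (2R)-2-[(3,5-dimethyl-1,2-oxazol-4-yl)methyl]-2,6-dimethylcyclohexan-1-one (both C6 epimers)
Conditions: H2 (1 atm), 5% Pd/C, EtOAc, 0 → 20 °C, stopped after 2 equiv H2
Reagents that add atoms: none
Why: Heterogeneous catalytic hydrogenation saturates both conjugated ring alkenes much faster than it cleaves the isoxazole N–O bond under neutral conditions, and the C6 epimer mixture it gives is harmless because C6 is reset in step 4.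

Step 3
Reactants: 4 (2R)-2-[(3,5-dimethyl-1,2-oxazol-4-yl)methyl]-2,6-dimethylcyclohexan-1-one (both C6 epimers)
Product: 5 {[(6R)-6-[(3,5-dimethyl-1,2-oxazol-4-yl)methyl]-2,6-dimethylcyclohex-1-en-1-yl]oxy}trimethylsilane
Conditions: Me3SiOTf, Et3N, CH2Cl2, 0 → 20 °C
Reagents that add atoms: trimethylsilyl trifluoromethanesulfonate, C[Si](C)(C)OS(=O)(=O)C(F)(F)F
Why: Soft enolisation (silyl triflate/amine silyl enol ether formation) can only enolise towards C6, the sole α-CH, so both epimers converge on one enol silane while the quaternary centre is untouched.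

Step 4
Reactants: 5 {[(6R)-6-[(3,5-dimethyl-1,2-oxazol-4-yl)methyl]-2,6-dimethylcyclohex-1-en-1-yl]oxy}trimethylsilane
Product: 6 (2R,6R)-2-[(3,5-dimethyl-1,2-oxazol-4-yl)methyl]-2,6-dimethylcyclohexan-1-one
Conditions: (R)-2'-methoxy-1,1'-binaphthalen-2-ol (1.1 equiv), SnCl4 (1.0 equiv), toluene, −78 °C; NaHCO3 work-up
Reagents that add atoms: none
Why: Enantioselective protonation of a silyl enol ether by a Lewis-acid-assisted chiral Brønsted acid (precedented for the 2,2,6-trimethylcyclohexanone enol silane) is reagent-controlled and delivers the proton to the face bearing the C2 methyl, so the C6 methyl ends up cis to the side chain (6R); the sense is taken from that precedent, and the antipodal binaphthol would be used if the first run shows the other epimer.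

Step 5
Reactants: 6 (2R,6R)-2-[(3,5-dimethyl-1,2-oxazol-4-yl)methyl]-2,6-dimethylcyclohexan-1-one
Product: 7 4-{[(1R,3R)-1,3-dimethyl-2-methylidenecyclohexyl]methyl}-3,5-dimethyl-1,2-oxazole
Conditions: Zn, CH2Br2, TiCl4, THF–CH2Cl2, 0 → 20 °C
Reagents that add atoms: dibromomethane, BrCBr
Why: Takai–Lombardo methylenation uses a non-basic geminal dimetallic reagent that converts hindered, enolisable ketones into 1,1-disubstituted alkenes without epimerising the adjacent C–H centre, which is thereby locked.

Step 6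
Reactants: 7 4-{[(1R,3R)-1,3-dimethyl-2-methylidenecyclohexyl]methyl}-3,5-dimethyl-1,2-oxazole
Product: 9 4-[(1R,3R)-1,3-dimethyl-2-methylidenecyclohexyl]butan-2-one, via enaminone 8 (not isolated)
Conditions: Mo(CO)6, MeCN–H2O, 80 °C; then 2 M NaOH, EtOH, 70 °C
Reagents that add atoms: water, O
Why: Reductive N–O cleavage of the isoxazole gives the vinylogous amide, and hydroxide hydrolyses it to the β-diketone and removes one acetyl group by retro-Claisen cleavage (the classical isoxazole unmasking of a 3-oxobutyl chain), under conditions that leave the exocyclic alkene and both stereocentres alone.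

Step 7
Reactants: 9 4-[(1R,3R)-1,3-dimethyl-2-methylidenecyclohexyl]butan-2-one
Product: 11 (3S)-3-methyl-5-[(1R,3R)-1,3-dimethyl-2-methylidenecyclohexyl]pent-1-yn-3-ol, via TMS-alkynol 10 (not isolated)
Conditions: Me3SiC≡CH, Me2Zn, trans-N,N'-bis(3,5-di-tert-butylsalicylidene)cyclohexane-1,2-diamine (20 mol%) of the handedness that delivers the (3S) product, toluene, 20 °C; then K2CO3, MeOH
Reagents that add atoms: ethynyltrimethylsilane, C#C[Si](C)(C)C
Why: Catalytic asymmetric addition of an alkynylzinc to a ketone (zinc–salen type) delivers the alkynyl group to the Re face of the methyl ketone under catalyst control to give the (S)-carbinol (the ring centres are too remote to matter), selectivity for methyl against a primary alkyl group being only moderate for this reaction type; the sense is checked in the first run, and the silyl group is removed in the same flask.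

Step 8
Reactants: 12 2,4-dimethoxyphenol
Product: 13 2,4,4-trimethoxycyclohexa-2,5-dien-1-one
Conditions: PhI(OAc)2, MeOH, 0 °C
Reagents that add atoms: methanol, CO
Why: Oxidative dearomatisation of a para-methoxyphenol with a hypervalent iodine reagent in methanol traps the phenoxonium ion at C4 and gives the quinone monoketal.

Step 9
Reactants: 11 (3S)-3-methyl-5-[(1R,3R)-1,3-dimethyl-2-methylidenecyclohexyl]pent-1-yn-3-ol; 13 2,4,4-trimethoxycyclohexa-2,5-dien-1-one
Product: 15 5-{[(3S)-3-methyl-5-[(1R,3R)-1,3-dimethyl-2-methylidenecyclohexyl]pent-1-yn-3-yl]oxy}-2,4-dimethoxyphenol, via Michael adduct 14 (not isolated)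
Conditions: KN(SiMe3)2, THF, −78 °C; 13 (1.5 equiv), −78 → −20 °C; AcOH; then pyridinium p-toluenesulfonate (10 mol%), CH2Cl2, 20 °C
Reagents that add atoms: none
Why: Proposed new method: the potassium alkoxide of 11 adds in an oxa-Michael sense to C5 of 13, the only unsubstituted enone β-carbon (C3 is deactivated by the C2 methoxy group), and mild acid then ionises the neighbouring ketal and eliminates methanol so that the ring rearomatises with the new ether meta to the phenol and ortho to a methoxy group, the carbinol C–O bond never being broken so that its configuration is kept; the closest known reaction type is conjugate addition of heteroatom and carbon nucleophiles to quinone monoketals followed by acid-induced loss of methanol.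

Step 10
Reactants: 15 5-{[(3S)-3-methyl-5-[(1R,3R)-1,3-dimethyl-2-methylidenecyclohexyl]pent-1-yn-3-yl]oxy}-2,4-dimethoxyphenol
Product: 16 metachromin B, (2S)-2-{2-[(1R,3R)-1,3-dimethyl-2-methylidenecyclohexyl]ethyl}-6,8-dimethoxy-2-methyl-2H-chromen-5-ol
Conditions: Ph3PAuNTf2 (2 mol%), CH2Cl2, 20 °C
Reagents that add atoms: none
Why: Gold-catalysed 6-endo-dig intramolecular hydroarylation of an aryl propargyl ether (alkyne π-activation, attack by the only free carbon ortho to the ether oxygen, protodeauration) closes the 2H-pyran ring at room temperature without touching the C2–O bond, so the tertiary ether centre stays (S).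

## Compound list

1 | 2,6-dimethylphenol | Cc1cccc(C)c1O | starting material
2 | 4-(bromomethyl)-3,5-dimethyl-1,2-oxazole | Cc1noc(C)c1CBr | starting material
3 | (6S)-6-[(3,5-dimethyl-1,2-oxazol-4-yl)methyl]-2,6-dimethylcyclohexa-2,4-dien-1-one | O=C1C(C)=CC=C[C@]1(C)Cc1c(C)noc1C | intermediate
4 | (2R)-2-[(3,5-dimethyl-1,2-oxazol-4-yl)methyl]-2,6-dimethylcyclohexan-1-one (both C6 epimers) | O=C1C(C)CCC[C@]1(C)Cc1c(C)noc1C | intermediate
5 | {[(6R)-6-[(3,5-dimethyl-1,2-oxazol-4-yl)methyl]-2,6-dimethylcyclohex-1-en-1-yl]oxy}trimethylsilane | C[Si](C)(C)OC1=C(C)CCC[C@]1(C)Cc1c(C)noc1C | intermediate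
6 | (2R,6R)-2-[(3,5-dimethyl-1,2-oxazol-4-yl)methyl]-2,6-dimethylcyclohexan-1-one | O=C1[C@H](C)CCC[C@]1(C)Cc1c(C)noc1C | intermediate
7 | 4-{[(1R,3R)-1,3-dimethyl-2-methylidenecyclohexyl]methyl}-3,5-dimethyl-1,2-oxazole | C=C1[C@H](C)CCC[C@]1(C)Cc1c(C)noc1C | intermediate
8 | (3Z)-4-amino-3-{[(1R,3R)-1,3-dimethyl-2-methylidenecyclohexyl]methyl}pent-3-en-2-one | C=C1[C@H](C)CCC[C@]1(C)C/C(C(C)=O)=C(\C)N | intermediate
9 | 4-[(1R,3R)-1,3-dimethyl-2-methylidenecyclohexyl]butan-2-one | C=C1[C@H](C)CCC[C@]1(C)CCC(C)=O | intermediate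
10 | (3S)-3-methyl-5-[(1R,3R)-1,3-dimethyl-2-methylidenecyclohexyl]-1-(trimethylsilyl)pent-1-yn-3-ol | C=C1[C@H](C)CCC[C@]1(C)CC[C@@](O)(C)C#C[Si](C)(C)C | intermediate
11 | (3S)-3-methyl-5-[(1R,3R)-1,3-dimethyl-2-methylidenecyclohexyl]pent-1-yn-3-ol | C=C1[C@H](C)CCC[C@]1(C)CC[C@@](O)(C)C#C | intermediate
12 | 2,4-dimethoxyphenol | COc1ccc(O)c(OC)c1 | starting material
13 | 2,4,4-trimethoxycyclohexa-2,5-dien-1-one | COC1=CC(OC)(OC)C=CC1=O | intermediate
14 | 5-{[(3S)-3-methyl-5-[(1R,3R)-1,3-dimethyl-2-methylidenecyclohexyl]pent-1-yn-3-yl]oxy}-2,4,4-trimethoxycyclohex-2-en-1-one (both C5 epimers) | C=C1[C@H](C)CCC[C@]1(C)CC[C@@](OC2CC(=O)C(OC)=CC2(OC)OC)(C)C#C | intermediate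
15 | 5-{[(3S)-3-methyl-5-[(1R,3R)-1,3-dimethyl-2-methylidenecyclohexyl]pent-1-yn-3-yl]oxy}-2,4-dimethoxyphenol | C=C1[C@H](C)CCC[C@]1(C)CC[C@@](Oc2cc(O)c(OC)cc2OC)(C)C#C | intermediate
16 | metachromin B, (2S)-2-{2-[(1R,3R)-1,3-dimethyl-2-methylidenecyclohexyl]ethyl}-6,8-dimethoxy-2-methyl-2H-chromen-5-ol | C=C1[C@H](C)CCC[C@]1(C)CC[C@@]1(C)C=Cc2c(O)c(OC)cc(OC)c2O1 | target

## Step count and risks

Total step count: 10. Longest linear sequence: 9 steps (steps 1–7, 9 and 10, from 1 to 16); step 8 is the one-step side branch.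

Stereocentres: the quaternary carbon is set in step 1, the ring CH(CH3) in step 4 (fixed by step 5), and the chromene C2 in step 7 (carried unchanged through steps 9 and 10).

The three steps most likely to fail:

Step 1. The ortho-C-alkylation itself has racemic precedent, but ligand-controlled enantioselectivity on a lithium phenolate is untested, and O-alkylation, para-alkylation and dimerisation of the dienone compete. The fallback sets out from 1 and comes back at 4, and replaces the dearomatising alkylation by desymmetrisation of a meso ketone. 1 is hydrogenated over Pd/C to cis-2,6-dimethylcyclohexanone F1. Lithium bis[(S)-1-phenylethyl]amide with Me3SiCl (or its antipode, whichever removes the right enantiotopic proton) gives {[(6S)-2,6-dimethylcyclohex-1-en-1-yl]oxy}trimethylsilane F2. MeLi then releases the lithium enolate, which is alkylated by 2 on the face away from the C6 methyl to give the (2R,6S) member of 4. Steps 3 and 4 then correct C6 as in the main route.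

Step 7. Catalyst discrimination between a methyl and a CH2CH2R group on a dialkyl ketone is only moderate, and the two C3 epimers would be hard to separate. The fallback sets out from 9 and comes back at 11, and sets the carbinol centre from alkene geometry instead. Horner–Wadsworth–Emmons reaction of 9 with triethyl phosphonoacetate and NaH gives ethyl (2E)-5-[(1R,3R)-1,3-dimethyl-2-methylidenecyclohexyl]-3-methylpent-2-enoate F3 (minor Z isomer removed). i-Bu2AlH gives (2E)-5-[(1R,3R)-1,3-dimethyl-2-methylidenecyclohexyl]-3-methylpent-2-en-1-ol F4. Sharpless epoxidation (Ti(OiPr)4, L-(+)-diethyl tartrate, t-BuOOH) gives [(2S,3S)-3-{2-[(1R,3R)-1,3-dimethyl-2-methylidenecyclohexyl]ethyl}-3-methyloxiran-2-yl]methanol F5. PPh3 in CCl4 gives (2R,3S)-2-(chloromethyl)-3-{2-[(1R,3R)-1,3-dimethyl-2-methylidenecyclohexyl]ethyl}-3-methyloxirane F6. n-BuLi (3 equiv) then fragments the epoxy chloride to the terminal propargylic alcohol 11, with the epoxide C–O bond at the carbinol carbon kept.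

Step 9. Intermolecular conjugate addition of a hindered tertiary alkoxide may be unfavourable or may revert before the ketal is eliminated. The fallback sets out from 11 (with 12) and comes back at 16, and makes the same C–O bond intramolecularly after the C–C bond. 12 is iodinated ortho to the hydroxyl (N-iodosuccinimide) to 2-iodo-4,6-dimethoxyphenol F7 and acetylated (Ac2O, pyridine) to 2-iodo-4,6-dimethoxyphenyl acetate F8. Sonogashira coupling with 11 (PdCl2(PPh3)2, CuI, Et3N) gives 2-{(3S)-3-hydroxy-3-methyl-5-[(1R,3R)-1,3-dimethyl-2-methylidenecyclohexyl]pent-1-yn-1-yl}-4,6-dimethoxyphenyl acetate F9. Semi-hydrogenation (H2, Pd/CaCO3 poisoned with Pb(OAc)2, quinoline) gives the (Z)-alkene 2-{(1Z,3S)-3-hydroxy-3-methyl-5-[(1R,3R)-1,3-dimethyl-2-methylidenecyclohexyl]pent-1-en-1-yl}-4,6-dimethoxyphenyl acetate F10. K2CO3 in MeOH frees the phenol 2-{(1Z,3S)-3-hydroxy-3-methyl-5-[(1R,3R)-1,3-dimethyl-2-methylidenecyclohexyl]pent-1-en-1-yl}-4,6-dimethoxyphenol F11. PhI(OAc)2 in MeOH then gives the quinone monoketal 6-{(1Z,3S)-3-hydroxy-3-methyl-5-[(1R,3R)-1,3-dimethyl-2-methylidenecyclohexyl]pent-1-en-1-yl}-2,4,4-trimethoxycyclohexa-2,5-dien-1-one F12. Its tertiary hydroxyl adds to the adjacent enone carbon in a six-membered oxa-Michael closure to give (2S)-2-{2-[(1R,3R)-1,3-dimethyl-2-methylidenecyclohexyl]ethyl}-6,8,8-trimethoxy-2-methyl-8,8a-dihydro-2H-chromen-5(4aH)-one F13, which loses methanol with pyridinium p-toluenesulfonate to give 16 directly.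

## Further compounds

F1 | step 1 | cis-2,6-dimethylcyclohexanone | C[C@H]1CCC[C@@H](C)C1=O
F2 | step 1 | {[(6S)-2,6-dimethylcyclohex-1-en-1-yl]oxy}trimethylsilane | C[Si](C)(C)OC1=C(C)CCC[C@@H]1C
F3 | step 7 | ethyl (2E)-5-[(1R,3R)-1,3-dimethyl-2-methylidenecyclohexyl]-3-methylpent-2-enoate | C=C1[C@H](C)CCC[C@]1(C)CC/C(C)=C/C(=O)OCC
F4 | step 7 | (2E)-5-[(1R,3R)-1,3-dimethyl-2-methylidenecyclohexyl]-3-methylpent-2-en-1-ol | C=C1[C@H](C)CCC[C@]1(C)CC/C(C)=C/CO
F5 | step 7 | [(2S,3S)-3-{2-[(1R,3R)-1,3-dimethyl-2-methylidenecyclohexyl]ethyl}-3-methyloxiran-2-yl]methanol | C=C1[C@H](C)CCC[C@]1(C)CC[C@]2(C)O[C@H]2CO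
F6 | step 7 | (2R,3S)-2-(chloromethyl)-3-{2-[(1R,3R)-1,3-dimethyl-2-methylidenecyclohexyl]ethyl}-3-methyloxirane | C=C1[C@H](C)CCC[C@]1(C)CC[C@]2(C)O[C@H]2CCl
F7 | step 9 | 2-iodo-4,6-dimethoxyphenol | Oc1c(I)cc(OC)cc1OC
F8 | step 9 | 2-iodo-4,6-dimethoxyphenyl acetate | CC(=O)Oc1c(I)cc(OC)cc1OC
F9 | step 9 | 2-{(3S)-3-hydroxy-3-methyl-5-[(1R,3R)-1,3-dimethyl-2-methylidenecyclohexyl]pent-1-yn-1-yl}-4,6-dimethoxyphenyl acetate | C=C1[C@H](C)CCC[C@]1(C)CC[C@@](O)(C)C#Cc1cc(OC)cc(OC)c1OC(C)=O
F10 | step 9 | 2-{(1Z,3S)-3-hydroxy-3-methyl-5-[(1R,3R)-1,3-dimethyl-2-methylidenecyclohexyl]pent-1-en-1-yl}-4,6-dimethoxyphenyl acetate | C=C1[C@H](C)CCC[C@]1(C)CC[C@@](O)(C)/C=C\c1cc(OC)cc(OC)c1OC(C)=O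
F11 | step 9 | 2-{(1Z,3S)-3-hydroxy-3-methyl-5-[(1R,3R)-1,3-dimethyl-2-methylidenecyclohexyl]pent-1-en-1-yl}-4,6-dimethoxyphenol | C=C1[C@H](C)CCC[C@]1(C)CC[C@@](O)(C)/C=C\c1cc(OC)cc(OC)c1O
F12 | step 9 | 6-{(1Z,3S)-3-hydroxy-3-methyl-5-[(1R,3R)-1,3-dimethyl-2-methylidenecyclohexyl]pent-1-en-1-yl}-2,4,4-trimethoxycyclohexa-2,5-dien-1-one | C=C1[C@H](C)CCC[C@]1(C)CC[C@@](O)(C)/C=C\C1=CC(OC)(OC)C=C(OC)C1=O
F13 | step 9 | (2S)-2-{2-[(1R,3R)-1,3-dimethyl-2-methylidenecyclohexyl]ethyl}-6,8,8-trimethoxy-2-methyl-8,8a-dihydro-2H-chromen-5(4aH)-one | C=C1[C@H](C)CCC[C@]1(C)CC[C@@]1(C)C=CC2C(=O)C(OC)=CC(OC)(OC)C2O1
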